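**Retrosynthetic overview** (labdane numbering: ring carbons C-1 to C-10, side chain C-11 to C-16)

- Functional-group level: the C-8 exocyclic methylene is carried as a C-8 ketone, C-9–H as C-9–CO2Me (activating group), and the 13Z acetoxy acid as a butenolide (temporary ring that locks the olefin geometry); the C-2 hydroxyl is carried as a silyl ether.
- Key disconnection C-9–C-11: acyclic β-keto ester 13 (C-1 to C-10) plus 4-vinylbutenolide 16 (C-11 to C-16). In one flask a 1,6-Michael addition joins them and SnCl4 then folds the chain, closing ring A first and ring B second.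
- Enabling feature: C-9 of ring B sits next to C-8, whose exocyclic methylene is a masked ketone. As the α-carbon of a C-8 ketone/C-9 ester it can act twice as a nucleophile, first toward C-11 and then toward the C-10 cation that closes ring B.
- Stereocontrol: the single stereocentre of 13 (C-2, from (R)-epichlorohydrin) directs C-5 and C-10 in the bicyclisation; C-9 is set thermodynamically next to the C-8 ketone. Chain 13 comes from epoxide opening by acetylide, carboalumination/formaldehyde and acetoacetate dianion alkylation.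

Key step: step 8

Remark: the 13,14-olefin of the target is read from the SMILES as Z (CH2OAc cis to CO2H), and the ring system as the ent-labdane series (2R,5R,9R,10R).

**Step 1**
Reactants: 1 (R)-epichlorohydrin; 2 isopropenylmagnesium bromide
Product: 4 (R)-2-(2-methylprop-2-en-1-yl)oxirane, via chlorohydrin 3 (not isolated)
Conditions: CuI (10 mol%), THF, −40 → −20 °C; then NaOH (aq), Et2O, 0 °C → rt
Reagents that add atoms: none
Why: Copper-catalysed Grignard opening of the epoxide at its CH2 terminus followed by Williamson closure of the chlorohydrin gives the homologous epoxide, and the stereocentre (future C-2) is not touched, so its configuration comes from 1.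

**Step 2**
Reactants: 4 (R)-2-(2-methylprop-2-en-1-yl)oxirane; 5 lithium acetylide ethylenediamine complex
Product: 6 (4R)-2-methylhept-1-en-6-yn-4-ol
Conditions: DMSO, 15 °C → rt; H2O work-up
Reagents that add atoms: none
Why: SN2 opening of the terminal epoxide by the acetylide at the unsubstituted carbon installs C-10/C-5 as a terminal alkyne and frees the C-2 carbinol without affecting its configuration.

**Step 3**
Reactants: 6 (4R)-2-methylhept-1-en-6-yn-4-ol
Product: 7 tert-butyl{[(4R)-2-methylhept-1-en-6-yn-4-yl]oxy}diphenylsilane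
Conditions: tert-butyl(chloro)diphenylsilane, imidazole, DMF, rt
Reagents that add atoms: tert-butyl(chloro)diphenylsilane, CC(C)(C)[Si](Cl)(c1ccccc1)c1ccccc1
Why: Standard silylation of a secondary alcohol; this bulky silyl ether should survive SnCl4, LiCl at 150 °C and KOH, and should stay equatorial in step 8.

**Step 4**
Reactants: 7 tert-butyl{[(4R)-2-methylhept-1-en-6-yn-4-yl]oxy}diphenylsilane
Product: 9 (2E,5R)-5-{[tert-butyl(diphenyl)silyl]oxy}-3,7-dimethylocta-2,7-dien-1-ol, via alkenyl(dimethyl)alane 8 (not isolated)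
Conditions: Me3Al (3 equiv), Cp2ZrCl2 (25 mol%), CH2Cl2, 0 °C → rt; then n-BuLi, THF, −78 °C; (CH2O)n, −78 °C → rt
Reagents that add atoms: trimethylaluminium, C[Al](C)C; paraformaldehyde (as formaldehyde), C=O
Why: Negishi carboalumination adds CH3 and Al syn across the alkyne with Al on the terminal carbon, and the derived aluminate reacts with formaldehyde with retention, so the (E)-C-5=C-10 olefin (C-1 trans to C-6) needed for a trans ring fusion is set here.

**Step 5**
Reactants: 9 (2E,5R)-5-{[tert-butyl(diphenyl)silyl]oxy}-3,7-dimethylocta-2,7-dien-1-ol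
Product: 10 {[(4R,6E)-8-bromo-2,6-dimethylocta-1,6-dien-4-yl]oxy}(tert-butyl)diphenylsilane
Conditions: CBr4, PPh3, CH2Cl2, 0 °C
Reagents that add atoms: carbon tetrabromide, BrC(Br)(Br)Br
Why: Appel reaction of a primary allylic alcohol under neutral conditions should leave the silyl ether and both olefins intact.

**Step 6**
Reactants: 10 {[(4R,6E)-8-bromo-2,6-dimethylocta-1,6-dien-4-yl]oxy}(tert-butyl)diphenylsilane; 11 methyl acetoacetate
Product: 13 methyl (6E,9R)-9-{[tert-butyl(diphenyl)silyl]oxy}-7,11-dimethyl-3-oxododeca-6,11-dienoate, via acetoacetate dianion 12 (not isolated)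
Conditions: 11, NaH, THF, 0 °C; n-BuLi, 0 °C; then 10, 0 °C → rt; dilute HCl
Reagents that add atoms: none
Why: γ-Alkylation of the acetoacetate dianion (its terminal carbanion is the more nucleophilic site) by SN2 on the primary allylic bromide gives the β-keto ester that makes C-9 doubly nucleophilic.

**Step 7**
Reactants: 14 4-bromofuran-2(5H)-one; 15 tributyl(vinyl)stannane
Product: 16 4-ethenylfuran-2(5H)-one
Conditions: Pd(PPh3)4 (5 mol%), BHT (cat.), THF, 65 °C; used at once as a solution
Reagents that add atoms: none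
Why: Stille coupling, in which zerovalent palladium inserts readily into the vinylogous acyl bromide and the vinyl group is transferred from tin.

**Step 8 (key step)**
Reactants: 13 methyl (6E,9R)-9-{[tert-butyl(diphenyl)silyl]oxy}-7,11-dimethyl-3-oxododeca-6,11-dienoate; 16 4-ethenylfuran-2(5H)-one
Product: 18 methyl (1S,4aR,7R,8aR)-7-{[tert-butyl(diphenyl)silyl]oxy}-5,5,8a-trimethyl-2-oxo-1-[2-(5-oxo-2,5-dihydrofuran-3-yl)ethyl]decahydronaphthalene-1-carboxylate, via acyclic Michael adduct 17 (not isolated)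
Conditions: DBU (10 mol%), CH2Cl2, 0 °C → rt; then SnCl4 (4 equiv), CH2Cl2, −78 → 0 °C
Reagents that add atoms: none
Why: Proposed new method: in stage 1 the C-9 carbanion of the β-keto ester adds 1,6 (vinylogous Michael) to the vinyl terminus C-11 of 16 and the dienolate is reprotonated at C-12, so the 13,14-olefin stays locked in the butenolide; in stage 2 the proton released from the tin-chelated β-keto ester adds to the terminal 1,1-disubstituted olefin, the C-4 cation is attacked by the C-5=C-10 olefin to close ring A (6-endo, chair) and the chelated enol carbon C-9 attacks the C-10 cation to close ring B (6-endo, chair). The closest known reactions are 1,6-additions of 1,3-dicarbonyl carbanions to dienyl esters and the SnCl4 bicyclisation of γ-geranylated acetoacetates; new are the one-flask combination and the termination by a fully substituted enol carbon, which creates the vicinal quaternary centres C-9 and C-10. C-5 and C-10 arise from antiperiplanar addition across the (E)-C-5=C-10 olefin in a chair–chair transition state (H-5 trans to CH3-20), and their absolute sense is dictated by C-2, whose silyloxy group stays equatorial to avoid 1,3-diaxial contacts with CH3-20 and the axial C-4 methyl. C-9 should form with the ester equatorial because tin chelation fixes the enol geometry, but this centre is re-set in step 9. The step needs 1,6- over 1,4-addition and mono-alkylation (secured by the fully substituted C-13 and the lower acidity of the adduct), C- over O-termination (both carbonyl oxygens are bound to tin and O-cyclisation is reversible) and initiation at the terminal olefin (the less hindered, 1,1-disubstituted one).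

**Step 9**
Reactants: 18 methyl (1S,4aR,7R,8aR)-7-{[tert-butyl(diphenyl)silyl]oxy}-5,5,8a-trimethyl-2-oxo-1-[2-(5-oxo-2,5-dihydrofuran-3-yl)ethyl]decahydronaphthalene-1-carboxylate
Product: 19 4-{2-[(1S,4aR,7R,8aR)-7-{[tert-butyl(diphenyl)silyl]oxy}-5,5,8a-trimethyl-2-oxodecahydronaphthalen-1-yl]ethyl}furan-2(5H)-one
Conditions: LiCl, H2O, DMSO, 150 °C
Reagents that add atoms: none
Why: Krapcho dealkoxycarbonylation (chloride SN2 at the ester methyl, loss of CO2) removes the activating group, and axial protonation and equilibration of the C-8 enol should place the C-9 side chain equatorial (H-9 cis to H-5, trans to CH3-20), the thermodynamic and required configuration.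

**Step 10**
Reactants: 19 4-{2-[(1S,4aR,7R,8aR)-7-{[tert-butyl(diphenyl)silyl]oxy}-5,5,8a-trimethyl-2-oxodecahydronaphthalen-1-yl]ethyl}furan-2(5H)-one
Product: 20 4-{2-[(1R,4aR,7R,8aR)-7-{[tert-butyl(diphenyl)silyl]oxy}-5,5,8a-trimethyl-2-methylidenedecahydronaphthalen-1-yl]ethyl}furan-2(5H)-one
Conditions: Zn, CH2Br2, TiCl4, THF/CH2Cl2, 0 °C → rt
Reagents that add atoms: dibromomethane, BrCBr
Why: Takai–Lombardo methylenation is non-basic and selective for ketones over lactones, so the hindered, epimerisable C-8 ketone should be methylenated without loss of the C-9 configuration.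

**Step 11**
Reactants: 20 4-{2-[(1R,4aR,7R,8aR)-7-{[tert-butyl(diphenyl)silyl]oxy}-5,5,8a-trimethyl-2-methylidenedecahydronaphthalen-1-yl]ethyl}furan-2(5H)-one
Product: 23 (2Z)-3-(acetoxymethyl)-5-[(1R,4aR,7R,8aR)-7-{[tert-butyl(diphenyl)silyl]oxy}-5,5,8a-trimethyl-2-methylidenedecahydronaphthalen-1-yl]pent-2-enoic acid, via potassium hydroxy-carboxylate 21 (not isolated), via dipotassium alkoxide-carboxylate 22 (not isolated)
Conditions: KOH (1.0 equiv), THF/H2O, rt; evaporate; KN(SiMe3)2 (1.1 equiv), THF/DMPU, −78 °C; Ac2O (1.5 equiv), −78 → 0 °C; dilute HCl to pH 3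
Reagents that add atoms: potassium hydroxide, [K+].[OH-]; acetic anhydride, CC(=O)OC(C)=O
Why: Saponification opens the butenolide to the (Z)-4-hydroxy-2-enoate with the ring-fixed geometry; the primary alkoxide should be acetylated far faster than the carboxylate, and once O-16 is capped relactonisation is blocked, so acidification should give the acetoxy acid.

**Step 12**
Reactants: 23 (2Z)-3-(acetoxymethyl)-5-[(1R,4aR,7R,8aR)-7-{[tert-butyl(diphenyl)silyl]oxy}-5,5,8a-trimethyl-2-methylidenedecahydronaphthalen-1-yl]pent-2-enoic acid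
Product: 24 (2Z)-3-(acetoxymethyl)-5-[(1R,4aR,7R,8aR)-7-hydroxy-5,5,8a-trimethyl-2-methylidenedecahydronaphthalen-1-yl]pent-2-enoic acid (CNP0292310.1)
Conditions: HF·pyridine, pyridine, THF, 0 °C → rt
Reagents that add atoms: none
Why: Fluoride-mediated silyl ether cleavage under buffered, non-basic conditions should free the equatorial C-2 hydroxyl without acetate migration, relactonisation or isomerisation of the exocyclic olefin.

**Compound list**

1 | (R)-epichlorohydrin, (R)-2-(chloromethyl)oxirane | ClC[C@H]1CO1 | starting material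
2 | isopropenylmagnesium bromide | C=C(C)[Mg]Br | starting material
3 | (R)-1-chloro-4-methylpent-4-en-2-ol (chlorohydrin, formed as its magnesium alkoxide) | C=C(C)C[C@@H](O)CCl | intermediate
4 | (R)-2-(2-methylprop-2-en-1-yl)oxirane | C=C(C)C[C@@H]1CO1 | intermediate
5 | lithium acetylide ethylenediamine complex | [Li+].[C-]#C.NCCN | starting material
6 | (4R)-2-methylhept-1-en-6-yn-4-ol | C=C(C)C[C@@H](O)CC#C | intermediate
7 | tert-butyl{[(4R)-2-methylhept-1-en-6-yn-4-yl]oxy}diphenylsilane | C=C(C)C[C@@H](O[Si](c1ccccc1)(c1ccccc1)C(C)(C)C)CC#C | intermediate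
8 | dimethyl[(1E,4R)-4-{[tert-butyl(diphenyl)silyl]oxy}-2,6-dimethylhepta-1,6-dien-1-yl]alane | C=C(C)C[C@@H](O[Si](c1ccccc1)(c1ccccc1)C(C)(C)C)C/C(C)=C/[Al](C)C | intermediate
9 | (2E,5R)-5-{[tert-butyl(diphenyl)silyl]oxy}-3,7-dimethylocta-2,7-dien-1-ol | C=C(C)C[C@@H](O[Si](c1ccccc1)(c1ccccc1)C(C)(C)C)C/C(C)=C/CO | intermediate
10 | {[(4R,6E)-8-bromo-2,6-dimethylocta-1,6-dien-4-yl]oxy}(tert-butyl)diphenylsilane | C=C(C)C[C@@H](O[Si](c1ccccc1)(c1ccccc1)C(C)(C)C)C/C(C)=C/CBr | intermediate
11 | methyl acetoacetate | CC(=O)CC(=O)OC | starting material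
12 | sodium lithium dianion (1,3-bis-enolate) of methyl acetoacetate | [Na+].[Li+].C=C([O-])C=C([O-])OC | intermediate
13 | methyl (6E,9R)-9-{[tert-butyl(diphenyl)silyl]oxy}-7,11-dimethyl-3-oxododeca-6,11-dienoate | C=C(C)C[C@@H](O[Si](c1ccccc1)(c1ccccc1)C(C)(C)C)C/C(C)=C/CCC(=O)CC(=O)OC | intermediate
14 | 4-bromofuran-2(5H)-one | BrC1=CC(=O)OC1 | starting material
15 | tributyl(vinyl)stannane | C=C[Sn](CCCC)(CCCC)CCCC | starting material
16 | 4-ethenylfuran-2(5H)-one (4-vinylbutenolide) | C=CC1=CC(=O)OC1 | intermediate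
17 | methyl (6E,9R)-9-{[tert-butyl(diphenyl)silyl]oxy}-7,11-dimethyl-3-oxo-2-[2-(5-oxo-2,5-dihydrofuran-3-yl)ethyl]dodeca-6,11-dienoate (both C-2 epimers, enolisable) | C=C(C)C[C@@H](O[Si](c1ccccc1)(c1ccccc1)C(C)(C)C)C/C(C)=C/CCC(=O)C(CCC1=CC(=O)OC1)C(=O)OC | intermediate
18 | methyl (1S,4aR,7R,8aR)-7-{[tert-butyl(diphenyl)silyl]oxy}-5,5,8a-trimethyl-2-oxo-1-[2-(5-oxo-2,5-dihydrofuran-3-yl)ethyl]decahydronaphthalene-1-carboxylate (trans-decalin, silyloxy and ester equatorial, side chain axial at C-9) | O=C1CC[C@@H]2C(C)(C)C[C@@H](O[Si](c3ccccc3)(c3ccccc3)C(C)(C)C)C[C@@]2(C)[C@]1(CCC1=CC(=O)OC1)C(=O)OC | intermediate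
19 | 4-{2-[(1S,4aR,7R,8aR)-7-{[tert-butyl(diphenyl)silyl]oxy}-5,5,8a-trimethyl-2-oxodecahydronaphthalen-1-yl]ethyl}furan-2(5H)-one (side chain equatorial at C-9) | O=C1CC[C@@H]2C(C)(C)C[C@@H](O[Si](c3ccccc3)(c3ccccc3)C(C)(C)C)C[C@@]2(C)[C@@H]1CCC1=CC(=O)OC1 | intermediate
20 | 4-{2-[(1R,4aR,7R,8aR)-7-{[tert-butyl(diphenyl)silyl]oxy}-5,5,8a-trimethyl-2-methylidenedecahydronaphthalen-1-yl]ethyl}furan-2(5H)-one | C=C1CC[C@@H]2C(C)(C)C[C@@H](O[Si](c3ccccc3)(c3ccccc3)C(C)(C)C)C[C@@]2(C)[C@@H]1CCC1=CC(=O)OC1 | intermediate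
21 | potassium (2Z)-4-hydroxy-3-{2-[(1R,4aR,7R,8aR)-7-{[tert-butyl(diphenyl)silyl]oxy}-5,5,8a-trimethyl-2-methylidenedecahydronaphthalen-1-yl]ethyl}but-2-enoate | C=C1CC[C@@H]2C(C)(C)C[C@@H](O[Si](c3ccccc3)(c3ccccc3)C(C)(C)C)C[C@@]2(C)[C@@H]1CC/C(=C/C(=O)[O-])CO.[K+] | intermediate
22 | dipotassium alkoxide-carboxylate of 21 | C=C1CC[C@@H]2C(C)(C)C[C@@H](O[Si](c3ccccc3)(c3ccccc3)C(C)(C)C)C[C@@]2(C)[C@@H]1CC/C(=C/C(=O)[O-])C[O-].[K+].[K+] | intermediate
23 | (2Z)-3-(acetoxymethyl)-5-[(1R,4aR,7R,8aR)-7-{[tert-butyl(diphenyl)silyl]oxy}-5,5,8a-trimethyl-2-methylidenedecahydronaphthalen-1-yl]pent-2-enoic acid | C=C1CC[C@@H]2C(C)(C)C[C@@H](O[Si](c3ccccc3)(c3ccccc3)C(C)(C)C)C[C@@]2(C)[C@@H]1CC/C(=C/C(=O)O)COC(C)=O | intermediate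
24 | (2Z)-3-(acetoxymethyl)-5-[(1R,4aR,7R,8aR)-7-hydroxy-5,5,8a-trimethyl-2-methylidenedecahydronaphthalen-1-yl]pent-2-enoic acid; (13Z)-16-acetoxy-2-hydroxy-ent-labda-8(17),13-dien-15-oic acid | C=C1CC[C@@H]2C(C)(C)C[C@@H](O)C[C@@]2(C)[C@@H]1CC/C(=C/C(=O)O)COC(C)=O | target

**Step count and risks**

Total step count: 12. Longest linear sequence: 11 steps (steps 1–6 and 8–12; step 7 is the side branch).

Steps most likely to fail:
1. Step 8 (Proposed new method). What may go wrong: ring-B closure may stall at the fully substituted enol carbon or end at oxygen instead of carbon, the Michael stage may over-alkylate, or the cascade may start at the internal olefin. Fallback with known chemistry, setting out from 13: SnCl4 (CH2Cl2, 0 °C → rt) should cyclise the unsubstituted β-keto ester, the precedented tin-mediated bicyclisation of γ-polyprenyl acetoacetates, to the bicyclic β-keto ester methyl (1S,4aR,7R,8aR)-7-{[tert-butyl(diphenyl)silyl]oxy}-5,5,8a-trimethyl-2-oxodecahydronaphthalene-1-carboxylate F1. Base-catalysed 1,6-Michael addition of F1 to 16 (DBU or Cs2CO3, MeCN, 40 °C), with attack from the axial face, should then give 18, where the route is rejoined.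
2. Step 11 (O-acetylation of the opened lactone). What may go wrong: relactonisation to 20 may compete with O-acetylation if the carboxylate is activated as a mixed anhydride before the alkoxide is capped. Fallback with known chemistry, setting out from 20: after saponification with KOH the carboxylate is alkylated with 2-(trimethylsilyl)ethoxymethyl chloride (DMF, 0 °C) to the hydroxy ester 2-(trimethylsilyl)ethoxymethyl (2Z)-4-hydroxy-3-{2-[(1R,4aR,7R,8aR)-7-{[tert-butyl(diphenyl)silyl]oxy}-5,5,8a-trimethyl-2-methylidenedecahydronaphthalen-1-yl]ethyl}but-2-enoate F2. Acetylation of F2 (Ac2O, pyridine, DMAP, 0 °C) should give the acetoxy ester 2-(trimethylsilyl)ethoxymethyl (2Z)-3-(acetoxymethyl)-5-[(1R,4aR,7R,8aR)-7-{[tert-butyl(diphenyl)silyl]oxy}-5,5,8a-trimethyl-2-methylidenedecahydronaphthalen-1-yl]pent-2-enoate F3. Cleavage of the alkoxymethyl ester of F3 with MgBr2·OEt2 (Et2O, rt) returns to the route at 23.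
3. Step 10 (methylenation of the C-8 ketone). What may go wrong: conversion of the hindered ketone may be incomplete, or the Lewis-acidic medium may move the new exocyclic double bond into the ring. Fallback with known chemistry, setting out from 19: Me3SiCH2MgCl with CeCl3 (THF, −78 °C) should add selectively to the ketone to give the β-hydroxysilane 4-{2-[(1S,4aR,7R,8aR)-7-{[tert-butyl(diphenyl)silyl]oxy}-2-hydroxy-5,5,8a-trimethyl-2-[(trimethylsilyl)methyl]decahydronaphthalen-1-yl]ethyl}furan-2(5H)-one F4, whose configuration at C-2 of the decalin is left unspecified (attack is expected anti to the angular methyl). Peterson elimination of F4 (TsOH cat., CH2Cl2, 0 °C) should then give 20 regiospecifically.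

**Further compounds**

F1 | step 8 | methyl (1S,4aR,7R,8aR)-7-{[tert-butyl(diphenyl)silyl]oxy}-5,5,8a-trimethyl-2-oxodecahydronaphthalene-1-carboxylate | O=C1CC[C@@H]2C(C)(C)C[C@@H](O[Si](c3ccccc3)(c3ccccc3)C(C)(C)C)C[C@@]2(C)[C@@H]1C(=O)OC
F2 | step 11 | 2-(trimethylsilyl)ethoxymethyl (2Z)-4-hydroxy-3-{2-[(1R,4aR,7R,8aR)-7-{[tert-butyl(diphenyl)silyl]oxy}-5,5,8a-trimethyl-2-methylidenedecahydronaphthalen-1-yl]ethyl}but-2-enoate | C=C1CC[C@@H]2C(C)(C)C[C@@H](O[Si](c3ccccc3)(c3ccccc3)C(C)(C)C)C[C@@]2(C)[C@@H]1CC/C(=C/C(=O)OCOCC[Si](C)(C)C)CO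
F3 | step 11 | 2-(trimethylsilyl)ethoxymethyl (2Z)-3-(acetoxymethyl)-5-[(1R,4aR,7R,8aR)-7-{[tert-butyl(diphenyl)silyl]oxy}-5,5,8a-trimethyl-2-methylidenedecahydronaphthalen-1-yl]pent-2-enoate | C=C1CC[C@@H]2C(C)(C)C[C@@H](O[Si](c3ccccc3)(c3ccccc3)C(C)(C)C)C[C@@]2(C)[C@@H]1CC/C(=C/C(=O)OCOCC[Si](C)(C)C)COC(C)=O
F4 | step 10 | 4-{2-[(1S,4aR,7R,8aR)-7-{[tert-butyl(diphenyl)silyl]oxy}-2-hydroxy-5,5,8a-trimethyl-2-[(trimethylsilyl)methyl]decahydronaphthalen-1-yl]ethyl}furan-2(5H)-one | C[Si](C)(C)CC1(O)CC[C@@H]2C(C)(C)C[C@@H](O[Si](c3ccccc3)(c3ccccc3)C(C)(C)C)C[C@@]2(C)[C@@H]1CCC1=CC(=O)OC1
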